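The target is disconnected at the bond between the quaternary lactone carbon C2 (bearing the ring oxygen and a carboxyl) and the neighbouring methine that carries the second carboxyl and the C10 chain. The 5-oxooxolane ring is treated as a dearomatised furan: a 5-silyloxyfuran-2-carboxylate adds through its ester-bearing C2 to the β-carbon of tert-butyl (E)-4-oxobut-2-enoate under chiral imidazolidinone iminium catalysis (vinylogous Mukaiyama–Michael addition). One operation makes this bond, both contiguous stereocentres and the butenolide, and leaves an aldehyde for Wittig attachment of the remaining chain. Hydrogenation, regioselective opening of O-trifluoroacetyl-D-malic anhydride by the terminal alcohol and acidolysis of the tert-butyl ester complete the synthesis.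

Key step: step 6

Remark on the chemistry: the target is read as (R) at the lactone carbon, (S) at the adjacent methine and (R) in the malate unit (D-malic acid); furanone 3 and its 2,5-dihydro tautomer are equivalent precursors of furan 4.

Step 1
Reactants: 1 2-oxoglutaric acid
Product: 2 5-(benzyloxy)-4,5-dioxopentanoic acid
Conditions: dicyclohexylamine (1.0 equiv), BnBr (1.0 equiv), DMF, 50 °C
Reagents that add atoms: benzyl bromide, BrCc1ccccc1
Why: With one equivalent of amine only the more acidic α-keto carboxyl (C1) is ionised, so SN2 O-alkylation of that carboxylate should give the 1-monoester (regioselective carboxylate alkylation).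

Step 2
Reactants: 2 5-(benzyloxy)-4,5-dioxopentanoic acid
Product: 3 benzyl 5-oxo-4,5-dihydrofuran-2-carboxylate
Conditions: Ac2O, NaOAc (cat.), 90 °C
Reagents that add atoms: none
Why: The acid is activated as a mixed anhydride and the ketone can enolise only toward C3, so intramolecular O-acylation (enol lactonisation of a γ-keto acid) should give a single five-membered enol lactone.

Step 3
Reactants: 3 benzyl 5-oxo-4,5-dihydrofuran-2-carboxylate
Product: 4 benzyl 5-[(triisopropylsilyl)oxy]furan-2-carboxylate
Conditions: TIPSOTf (1.1 equiv), Et3N (1.5 equiv), CH2Cl2, 0 °C to rt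
Reagents that add atoms: triisopropylsilyl trifluoromethanesulfonate, CC(C)[Si](OS(=O)(=O)C(F)(F)F)(C(C)C)C(C)C
Why: Soft enolisation at C4 and O-silylation aromatise the furanone to the 2-silyloxyfuran (standard silyl dienol ether formation from butenolides), and the bulky silyl group should make the furan isolable.

Step 4
Reactants: 5 tert-butyl 2-(diethoxyphosphoryl)acetate; 6 2,2-dimethoxyacetaldehyde (60 % in water)
Product: 7 tert-butyl (2E)-4,4-dimethoxybut-2-enoate
Conditions: K2CO3, H2O/THF, rt
Reagents that add atoms: none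
Why: Horner–Wadsworth–Emmons olefination with a stabilised phosphonate anion should give the E-enoate, and the aqueous carbonate base tolerates the aqueous aldehyde.

Step 5
Reactants: 7 tert-butyl (2E)-4,4-dimethoxybut-2-enoate
Product: 8 tert-butyl (2E)-4-oxobut-2-enoate
Conditions: Amberlyst-15, acetone/H2O, rt
Reagents that add atoms: water, O
Why: Acid-catalysed acetal hydrolysis unmasks the aldehyde under conditions too mild to cleave the tert-butyl ester, and the E geometry is the thermodynamically preferred one.

Step 6
Reactants: 4 benzyl 5-[(triisopropylsilyl)oxy]furan-2-carboxylate; 8 tert-butyl (2E)-4-oxobut-2-enoate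
Product: 9 benzyl (2R)-2-[(2S)-1-(tert-butoxy)-1,4-dioxobutan-2-yl]-5-oxo-2,5-dihydrofuran-2-carboxylate
Conditions: (2R,5R)-5-benzyl-2-tert-butyl-3-methylimidazolidin-4-one (20 mol %), TfOH (20 mol %), H2O (2 equiv), CHCl3, −20 °C
Reagents that add atoms: none
Why: The amine salt condenses with enal 8 to an E-iminium ion, furan 4 attacks C2 of 8 (β to the aldehyde) through its ester-bearing C2, and water then takes the silyl group as the silanol and hydrolyses the enamine, so the aromatic furan ends as the 2(5H)-furanone and the catalyst is returned. The closest known reaction type is the imidazolidinone-catalysed vinylogous Mukaiyama–Michael addition of 5-substituted 2-silyloxyfurans to enals, a dearomatising route to γ,γ-disubstituted butenolides that extends to alkoxycarbonyl-substituted furans and 4-oxobut-2-enoates. No ring is closed: the lactone ring of the target is the furan ring itself, delivered by dearomatisation. The methine centre is under catalyst control, since the benzyl group of the (2R,5R)-catalyst covers the Si face of C2 of the iminium ion, so the furan should bond to the Re face and give the (S) configuration. The quaternary centre is set by simple diastereoselection, which here must run through the Re face of furan C2 (like topicity, a compact endo-type arrangement of the furan over the iminium ion); this selectivity responds to acid co-catalyst and solvent in this reaction class, and the triflate salt in chloroform is chosen to favour the like mode. The step also needs 1,4- over 1,2-addition and attack through furan C2 rather than C4: iminium activation by the bulky amine secures the first, the γ-reactivity of 2-silyloxyfurans the second, and the tert-butyl ester, which the amine cannot activate, fixes the new bond at the ester-bearing carbon of the enal.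

Step 7
Reactants: 10 8-bromooctan-1-ol
Product: 11 {[(8-bromooctyl)oxy]methyl}benzene
Conditions: benzyl 2,2,2-trichloroacetimidate, TfOH (cat.), CH2Cl2/cyclohexane, rt
Reagents that add atoms: benzyl 2,2,2-trichloroacetimidate, ClC(Cl)(Cl)C(=N)OCc1ccccc1
Why: Acid-catalysed benzylation with the trichloroacetimidate avoids an alkoxide, which would displace the primary bromide.

Step 8
Reactants: 11 {[(8-bromooctyl)oxy]methyl}benzene
Product: 12 [8-(benzyloxy)octyl]triphenylphosphonium bromide
Conditions: PPh3, MeCN, reflux
Reagents that add atoms: triphenylphosphine, c1ccc(P(c2ccccc2)c2ccccc2)cc1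
Why: SN2 quaternisation of triphenylphosphine by the primary bromide.

Step 9
Reactants: 12 [8-(benzyloxy)octyl]triphenylphosphonium bromide; 9 benzyl (2R)-2-[(2S)-1-(tert-butoxy)-1,4-dioxobutan-2-yl]-5-oxo-2,5-dihydrofuran-2-carboxylate
Product: 14 benzyl (2R)-2-[(2S,4Z)-12-(benzyloxy)-1-(tert-butoxy)-1-oxododec-4-en-2-yl]-5-oxo-2,5-dihydrofuran-2-carboxylate, via phosphonium ylide 13 (not isolated)
Conditions: NaN(SiMe3)2, THF, −78 °C; then 9, −78 to −20 °C
Reagents that add atoms: none
Why: Wittig olefination, in which the non-stabilised ylide should add to the aldehyde at −78 °C faster than it deprotonates it or attacks the butenolide; the alkene geometry (mainly Z) is irrelevant because the double bond is hydrogenated next, and neither stereocentre is touched.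

Step 10
Reactants: 14 benzyl (2R)-2-[(2S,4Z)-12-(benzyloxy)-1-(tert-butoxy)-1-oxododec-4-en-2-yl]-5-oxo-2,5-dihydrofuran-2-carboxylate
Product: 15 (2R)-2-[(2S)-1-(tert-butoxy)-12-hydroxy-1-oxododecan-2-yl]-5-oxooxolane-2-carboxylic acid
Conditions: H2 (1 atm), Pd/C (10 %), EtOAc/MeOH, rt
Reagents that add atoms: none
Why: Heterogeneous hydrogenation should saturate the chain alkene and the butenolide C=C and hydrogenolyse the benzyl ester and benzyl ether in one operation, while the tert-butyl ester, the lactone and both stereocentres are untouched under neutral conditions.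

Step 11
Reactants: 16 (R)-malic acid (D-malic acid)
Product: 17 (3R)-2,5-dioxooxolan-3-yl 2,2,2-trifluoroacetate
Conditions: (CF3CO)2O (neat), 0 °C to rt; evaporate
Reagents that add atoms: trifluoroacetic anhydride, O=C(OC(=O)C(F)(F)F)C(F)(F)F
Why: Trifluoroacetic anhydride acylates the hydroxyl and dehydrates the diacid to the five-membered anhydride without touching the stereocentre (known preparation of O-acyl malic anhydrides).

Step 12
Reactants: 15 (2R)-2-[(2S)-1-(tert-butoxy)-12-hydroxy-1-oxododecan-2-yl]-5-oxooxolane-2-carboxylic acid; 17 (3R)-2,5-dioxooxolan-3-yl 2,2,2-trifluoroacetate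
Product: 19 (2R)-2-[(2S)-1-(tert-butoxy)-12-{[(2R)-3-carboxy-2-hydroxypropanoyl]oxy}-1-oxododecan-2-yl]-5-oxooxolane-2-carboxylic acid, via O-trifluoroacetyl malate ester 18 (not isolated)
Conditions: 17 (3 equiv), THF, 0 °C to rt, no base; then H2O/THF, rt
Reagents that add atoms: none
Why: Base-free alcoholysis of the cyclic anhydride should occur at the more electrophilic carbonyl next to the trifluoroacetoxy-bearing carbon and give the 1-ester of malic acid (known regioselective opening of O-acyl malic anhydrides); the labile trifluoroacetate is hydrolysed on aqueous work-up, and without base neither elimination to maleic anhydride nor enolisation of the (R)-centre is expected.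

Step 13
Reactants: 19 (2R)-2-[(2S)-1-(tert-butoxy)-12-{[(2R)-3-carboxy-2-hydroxypropanoyl]oxy}-1-oxododecan-2-yl]-5-oxooxolane-2-carboxylic acid
Product: 20 (2R)-2-[(1S)-1-carboxy-11-{[(2R)-3-carboxy-2-hydroxypropanoyl]oxy}undecyl]-5-oxooxolane-2-carboxylic acid
Conditions: CF3CO2H/CH2Cl2 (1:1), rt; evaporate, MeCN/H2O
Reagents that add atoms: none
Why: Acidolysis of the tert-butyl ester (loss of the tert-butyl cation as isobutene) frees the last carboxylic acid without hydrolytic conditions, so the malate ester and the lactone should stay intact.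

Compound list
1 | 2-oxoglutaric acid (2-oxopentanedioic acid) | O=C(O)CCC(=O)C(=O)O | starting material
2 | 5-(benzyloxy)-4,5-dioxopentanoic acid | O=C(O)CCC(=O)C(=O)OCc1ccccc1 | intermediate
3 | benzyl 5-oxo-4,5-dihydrofuran-2-carboxylate | O=C1CC=C(C(=O)OCc2ccccc2)O1 | intermediate
4 | benzyl 5-[(triisopropylsilyl)oxy]furan-2-carboxylate | CC(C)[Si](Oc1ccc(C(=O)OCc2ccccc2)o1)(C(C)C)C(C)C | intermediate
5 | tert-butyl 2-(diethoxyphosphoryl)acetate | CCOP(=O)(CC(=O)OC(C)(C)C)OCC | starting material
6 | 2,2-dimethoxyacetaldehyde | COC(OC)C=O | starting material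
7 | tert-butyl (2E)-4,4-dimethoxybut-2-enoate | COC(OC)/C=C/C(=O)OC(C)(C)C | intermediate
8 | tert-butyl (2E)-4-oxobut-2-enoate | O=C/C=C/C(=O)OC(C)(C)C | intermediate
9 | benzyl (2R)-2-[(2S)-1-(tert-butoxy)-1,4-dioxobutan-2-yl]-5-oxo-2,5-dihydrofuran-2-carboxylate | O=CC[C@H](C(=O)OC(C)(C)C)[C@@]1(C(=O)OCc2ccccc2)C=CC(=O)O1 | intermediate
10 | 8-bromooctan-1-ol | OCCCCCCCCBr | starting material
11 | {[(8-bromooctyl)oxy]methyl}benzene | BrCCCCCCCCOCc1ccccc1 | intermediate
12 | [8-(benzyloxy)octyl]triphenylphosphonium bromide | [Br-].c1ccccc1COCCCCCCCC[P+](c1ccccc1)(c1ccccc1)c1ccccc1 | intermediate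
13 | [8-(benzyloxy)octylidene]triphenyl-λ5-phosphane (ylide) | c1ccccc1COCCCCCCCC=P(c1ccccc1)(c1ccccc1)c1ccccc1 | intermediate (not isolated)
14 | benzyl (2R)-2-[(2S,4Z)-12-(benzyloxy)-1-(tert-butoxy)-1-oxododec-4-en-2-yl]-5-oxo-2,5-dihydrofuran-2-carboxylate | c1ccccc1COCCCCCCC/C=C\C[C@H](C(=O)OC(C)(C)C)[C@@]1(C(=O)OCc2ccccc2)C=CC(=O)O1 | intermediate
15 | (2R)-2-[(2S)-1-(tert-butoxy)-12-hydroxy-1-oxododecan-2-yl]-5-oxooxolane-2-carboxylic acid | OCCCCCCCCCC[C@H](C(=O)OC(C)(C)C)[C@@]1(C(=O)O)CCC(=O)O1 | intermediate
16 | (R)-malic acid (D-malic acid) | O=C(O)C[C@@H](O)C(=O)O | starting material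
17 | (3R)-2,5-dioxooxolan-3-yl 2,2,2-trifluoroacetate | O=C1C[C@@H](OC(=O)C(F)(F)F)C(=O)O1 | intermediate
18 | (2R)-2-[(2S)-1-(tert-butoxy)-12-{[(2R)-3-carboxy-2-(trifluoroacetoxy)propanoyl]oxy}-1-oxododecan-2-yl]-5-oxooxolane-2-carboxylic acid | O=C(O)C[C@@H](OC(=O)C(F)(F)F)C(=O)OCCCCCCCCCC[C@H](C(=O)OC(C)(C)C)[C@@]1(C(=O)O)CCC(=O)O1 | intermediate (not isolated)
19 | (2R)-2-[(2S)-1-(tert-butoxy)-12-{[(2R)-3-carboxy-2-hydroxypropanoyl]oxy}-1-oxododecan-2-yl]-5-oxooxolane-2-carboxylic acid | O=C(O)C[C@@H](O)C(=O)OCCCCCCCCCC[C@H](C(=O)OC(C)(C)C)[C@@]1(C(=O)O)CCC(=O)O1 | intermediate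
20 | (2R)-2-[(1S)-1-carboxy-11-{[(2R)-3-carboxy-2-hydroxypropanoyl]oxy}undecyl]-5-oxooxolane-2-carboxylic acid | O=C(O)C[C@@H](O)C(=O)OCCCCCCCCCC[C@H](C(=O)O)[C@@]1(C(=O)O)CCC(=O)O1 | target

Total step count: 13. Longest linear sequence: 8 steps (steps 1, 2, 3, 6, 9, 10, 12, 13).

Steps most likely to fail

Step 6. The furan may bond through the wrong face of its C2 (unlike instead of like topicity), or an uncatalysed background addition may erode the enantioselectivity. The fallback sets out from 4 and comes back at 9, and replaces iminium activation by two-point Lewis-acid activation of an imide. Mono-tert-butyl fumarate is converted through its pivaloyl mixed anhydride (PivCl, Et3N, then oxazolidin-2-one, LiCl, THF) into tert-butyl (2E)-4-oxo-4-(2-oxo-1,3-oxazolidin-3-yl)but-2-enoate F1. Furan 4 is added to it with Cu(OTf)2 (divalent copper) and a tert-butyl-bis(oxazoline) ligand (10 mol %) in CH2Cl2 at −78 °C with (CF3)2CHOH as silyl acceptor, the ligand enantiomer being chosen for attack on the Re face of the ester-bearing carbon. The chelated s-cis imide has a different transition-state geometry and should give benzyl (2R)-2-[(2S)-1-(tert-butoxy)-1,4-dioxo-4-(2-oxo-1,3-oxazolidin-3-yl)butan-2-yl]-5-oxo-2,5-dihydrofuran-2-carboxylate F2. NaBH4 in THF/H2O at 0 °C reduces the imide to benzyl (2R)-2-[(2S)-1-(tert-butoxy)-4-hydroxy-1-oxobutan-2-yl]-5-oxo-2,5-dihydrofuran-2-carboxylate F3, and Dess–Martin periodinane in CH2Cl2 oxidises it to 9.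

Step 9. The basic ylide may enolise the aldehyde, which can then expel the furanolate (retro-Michael cleavage) or epimerise the methine, or the ylide may add to the butenolide. The fallback sets out from 9 and comes back at 15, and attaches the chain without base. Takai–Lombardo methylenation (Zn, CH2Br2, TiCl4, THF/CH2Cl2, 0 °C) gives benzyl (2R)-2-[(2S)-1-(tert-butoxy)-1-oxopent-4-en-2-yl]-5-oxo-2,5-dihydrofuran-2-carboxylate F4. Cross-metathesis with [(non-8-en-1-yloxy)methyl]benzene F5 (from non-8-en-1-ol, NaH, BnBr, THF) using the second-generation Grubbs catalyst in CH2Cl2 at 40 °C gives benzyl (2R)-2-[(2S,4E)-12-(benzyloxy)-1-(tert-butoxy)-1-oxododec-4-en-2-yl]-5-oxo-2,5-dihydrofuran-2-carboxylate F6 (an E/Z mixture is acceptable). Hydrogenation under the conditions of step 10 gives 15.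

Step 2. Acyclic enol acetate or acylal formation may compete with lactonisation, and the α-keto ester may decompose in hot anhydride. The fallback sets out from 2 and comes back at 3, and goes through the acid chloride at low temperature. Oxalyl chloride with catalytic DMF in CH2Cl2 at 0 °C converts 2 into its cyclic pseudo-acid chloride, benzyl 2-chloro-5-oxooxolane-2-carboxylate F7 (the ring tautomer of the γ-keto acid chloride), and Et3N at 0 °C eliminates HCl to give 3, which can be silylated as in step 3.

Further compounds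
F1 | step 6 | tert-butyl (2E)-4-oxo-4-(2-oxo-1,3-oxazolidin-3-yl)but-2-enoate | O=C(/C=C/C(=O)N1CCOC1=O)OC(C)(C)C
F2 | step 6 | benzyl (2R)-2-[(2S)-1-(tert-butoxy)-1,4-dioxo-4-(2-oxo-1,3-oxazolidin-3-yl)butan-2-yl]-5-oxo-2,5-dihydrofuran-2-carboxylate | O=C(C[C@H](C(=O)OC(C)(C)C)[C@@]1(C(=O)OCc2ccccc2)C=CC(=O)O1)N1CCOC1=O
F3 | step 6 | benzyl (2R)-2-[(2S)-1-(tert-butoxy)-4-hydroxy-1-oxobutan-2-yl]-5-oxo-2,5-dihydrofuran-2-carboxylate | OCC[C@H](C(=O)OC(C)(C)C)[C@@]1(C(=O)OCc2ccccc2)C=CC(=O)O1
F4 | step 9 | benzyl (2R)-2-[(2S)-1-(tert-butoxy)-1-oxopent-4-en-2-yl]-5-oxo-2,5-dihydrofuran-2-carboxylate | C=CC[C@H](C(=O)OC(C)(C)C)[C@@]1(C(=O)OCc2ccccc2)C=CC(=O)O1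
F5 | step 9 | [(non-8-en-1-yloxy)methyl]benzene | C=CCCCCCCCOCc1ccccc1
F6 | step 9 | benzyl (2R)-2-[(2S,4E)-12-(benzyloxy)-1-(tert-butoxy)-1-oxododec-4-en-2-yl]-5-oxo-2,5-dihydrofuran-2-carboxylate | c1ccccc1COCCCCCCC/C=C/C[C@H](C(=O)OC(C)(C)C)[C@@]1(C(=O)OCc2ccccc2)C=CC(=O)O1
F7 | step 2 | benzyl 2-chloro-5-oxooxolane-2-carboxylate (racemic) | O=C1CCC(Cl)(C(=O)OCc2ccccc2)O1
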